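(Readings and results stem from a simulated flask from invented constants; the scatter is artificial.)

Commit first to one constant, and let this flask's X hang on it.

all flasks: Q 0.30 M

| charge | Z | D | remark | time |
|---|---|---|---|---|
| blue | 67 mM | 16 mM | run made earlier |  |
| red | 110 mM | 16 mM | run made earlier |  |
| ochre | 48 mM | 24 mM | run made earlier |  |
| flask | 48 mM | 16 mM |  | 8.0 h |

| run | time / h | X / % | L / % |
|---|---|---|---|
| blue | 0.333 | 0 | 4.7 |
| blue | 1.00 | 0.7 | 12.3 |
| blue | 2.00 | 2.6 | 16.3 |
| blue | 3.00 | 7.6 | 17.3 |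
| blue | 4.00 | 12.7 | 17.8 |
| blue | 5.00 | 20.1 | 15.2 |
| blue | 6.00 | 26.1 | 16.3 |
| red | 1.00 | 1.5 | 11.5 |
| red | 2.00 | 5.3 | 14.7 |
| red | 3.00 | 13.6 | 14.3 |
| red | 4.00 | 21.7 | 12.9 |
| red | 5.00 | 31.6 | 12.3 |
| red | 6.00 | 41.2 | 13.6 |
| ochre | 0.500 | 0 | 7.6 |
| ochre | 1.50 | 0 | 16.3 |
| ochre | 3.00 | 2.1 | 20.6 |
| ochre | 5.00 | 9.1 | 20.3 |
| ochre | 6.00 | 12.4 | 20.9 |

(readings scatter by 0.5 percentage points)

- Q is a solid; its amount is given per volume of the solution
- the earlier runs were read with a standard deviation of 0.5 percentage points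
- at the start none of Q is in solution
- L means what is dissolved; the solid is not counted in it

* X present at 8.0 h, in percent of the Q charged
* L present at 8.0 h, in percent of the Q charged

*What do the runs show?* Q dissolves into L, and X appears after a lag. Over the late readings, the rate of X divided by L gives a pseudo-first-order constant k: 0.393 h⁻¹ in blue, 0.736 h⁻¹ in red, 0.165 h⁻¹ in ochre.

*Against what does k scale?* Against W, the Z charged minus the D charged. The mean of k/W over these runs is κ, 7.48 M⁻¹ h⁻¹, the X constant per unit of Z in excess of D.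

*And this flask?* W is 32.0 mM, so k is 0.239 h⁻¹. The late X lines meet zero at 2.10 h in blue and 2.39 h in ochre; I take their mean. With ochre's plateau L of 20.8%, since ochre has the same Z, X comes to 28.6%.

*But this flask's k is larger than ochre's, so isn't that L too high?* Yes. Putting k back in, on a straight line between ochre and blue's plateau of 17.1%, L becomes 19.6% and X 26.9%. I commit to those.

The forecast gives X 26% and L 19%, each a little under mine, and for the lag says “so I take about 2 h here”.

The flask gives X 26.5% and L 14.8%, lower than my L, with Q at 0% by then.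

L + J → J + X (k = 0.140 M⁻¹ min⁻¹); L → G (k = 0.00720 min⁻¹); J + D → E (k = 160 M⁻¹ min⁻¹); Z → J (k = 0.00840 min⁻¹); Q ⇌ L, rate k5*(cs5 - [L]) while solid is left; crystals form when [L] > cs5 (solubility = 0.210 M, k = 0.00410 min⁻¹) At 3.69 h the step to G uses L 2.1 times as fast as the step to X, and its half-life of 1.6 h is shorter than the 2.90 h that κW gives for X. Reckoned with κW, that split gives X 35.6% of the L used, and at 80.0 h this flask holds X 32.1%. With 0.19 M of Z and the same half-life, the reckoning with κW gives X 75.1% of the L used, and at 8.00 h that neighbour flask holds X 70.4% against G 28.9%.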